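## The problem

The target 21 is a chalcone. Ring A (2',4'-dihydroxy-6'-methoxy) carries at C3' a hydrated lavandulyl chain, ArCH2-CH(isopropenyl)-CH2CH2-C(OH)Me2, and ring B is a 2,4-dihydroxyphenyl group joined through an E enone. No ring has to be built; three carbon units must be attached to a phloroglucinol core at the right positions and one branched chain must be assembled. The only stereocentre is C2 of the chain (C1 = benzylic CH2). It is acyclic and remote from every other functional group, so nothing in the molecule can direct it and a catalyst or reagent must set it. Once set it is at risk only if the allylic C-H is metalated or the isopropenyl group is protonated. The fragile parts are the 2'-hydroxychalcone (closes to a flavanone in acid or base, Michael acceptor), the isopropenyl group flanked by two ortho phenols (acid closes a chroman), the tertiary alcohol (ionises in strong acid) and the free polyphenol rings (air oxidation). Two features open the route. C2 bears an isopropenyl group beside a CH2Ar group, which is the pattern left when a carbon nucleophile attacks the inner alkene carbon of ArCH2-CH=C(CH3)-CH2X in the SN2' sense, so the C2-C3 bond, the stereocentre and the 1,1-disubstituted alkene can arise together from an oxidised prenyl group. Before acylation ring A is symmetric (chain between two equal oxygens, OMe para), so the first metalation has one doubly activated site and the second has two equivalent sites.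

## Retrosynthesis

**21 to 20.** No skeletal bond is cut. The four phenols are masked as MOM ethers and the tertiary alcohol as a triethylsilyl ether, so that one mild acid treatment ends the synthesis. MOM is kept on ring A because it directs both metalations. The forward step must free five oxygens without protonating the isopropenyl group or closing the flavanone.

**20 to 16 and 18.** The Cα=Cβ bond of the enone is cut (Claisen-Schmidt condensation). The neighbouring cut, ring A to carbonyl with a whole cinnamoyl unit, would ask a hindered aryl anion to choose 1,2 over 1,4 addition. The aldol route can only give the linear E enone, since acetophenone 16 has one enolisable site and aldehyde 18 has none. 18 is one step from 2,4-dihydroxybenzaldehyde 17.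

**16 to 13.** The aryl-acetyl bond is cut. Directed lithiation between OMOM and OMe gives aryllithium 14, and an N-methoxy-N-methyl amide stops the addition at the ketone stage through adduct 15. The two open ring positions of 13 are interchanged by rotation about the aryl-CH2 bond, so no regiochemical question arises. The reaction must leave the allylic stereocentre unmetalated.

**13 to 9 and 12 (key cut).** The C2-C3 bond of the chain is cut with transposition of the alkene. Grignard reagent 12 attacks the gamma carbon of E allylic chloride 9 under chiral copper catalysis. The alternatives (auxiliary enolate alkylation followed by methylenation, or conjugate addition) would build the isopropenyl group later from a carbonyl next to an epimerisable centre. The precursors are an achiral arene and a four-carbon Grignard reagent. The reaction must deliver gamma over alpha attack and one alkene face.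

**9 to 7 to 6.** C-Cl and C-O bonds only. Chloride 9 comes from E allylic alcohol 7 via mesylate 8, and 7 from prenyl arene 6 by SeO2 oxidation, which selects the E methyl group. The alkene geometry that the key step reads is therefore fixed by a stereospecific pericyclic sequence.

**6 to 2 and 3; 2 to 1.** The aryl-CH2 bond is cut. Lithiation of bis-MOM ether 2 between its two OMOM groups gives aryllithium 4, copper exchange gives arylcopper 5, and prenyl bromide 3 alkylates it. 2 is one step from 5-methoxyresorcinol 1.

**12 to 11 to 10.** The C-Mg bond comes from bromide 11, the silyl ether of commercial 4-bromo-2-methylbutan-2-ol 10. Oxygen sits gamma to magnesium, so the reagent cannot eliminate.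

## Roads not taken

**Alternative 1: phenol-directed rhodium hydroacylation.** The cut is the carbonyl-Cα bond of the enone together with the Cβ-H bond. Ring A salicylaldehyde A2 and 1-ethynyl-2,4-bis(methoxymethoxy)benzene A3 would react under [RhCl(cod)]2, dppf and Na2CO3 to give A1, the target with ring B still as MOM ethers.
- Merits: no enolate, no strong base, full atom economy, E geometry from syn insertion, and ring A needs no protection in the coupling.
- Weak points: with a terminal arylalkyne the insertion regiochemistry is not strongly biased, so the branched 1,1-disubstituted enone competes. Decarbonylation of the acyl rhodium hydride drains electron-rich, di-ortho-substituted aldehydes. A2 must be made from 13 by formylation and acid deprotection, and A1 needs acid again, so the free phenol/isopropenyl pair meets acid twice. A3 costs a homologation of 18.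
- Comparison: this step does not address the stereocentre, so the SN2' event would still be needed. It is better than the chosen plan in sparing the hindered ketone a long exposure to hydroxide. The chosen plan sets against this the unambiguous regiochemistry and geometry of an aldol condensation and a single acid treatment.

**Alternative 2: late Negishi union.** The cut is the ring A C3'-CH2 bond. The homochiral primary alkylzinc iodide A5 and the fully protected 3'-bromochalcone A6 would couple under Pd(OAc)2 with SPhos or CPhos to give A4, which is identical with 20.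
- Merits: this is the more convergent plan. The chalcone is built from achiral material, the stereocentre travels in a small fragment whose purity is easy to assay, and the enone never meets an organolithium.
- Weak points: the C-Br bond of A6 lies between two OMOM groups, which slows oxidative addition of zerovalent palladium and reductive elimination. The alkylpalladium intermediate has its only beta hydrogen on the stereocentre, so beta-hydride elimination and reinsertion would erase or move that centre when reductive elimination is slow. The enone of A6 is open to conjugate addition by the zinc reagent. A6 needs a regioselective bromination. A5 needs its own asymmetric synthesis, most simply the same copper SN2' step on a smaller allylic chloride and then three or four further steps.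
- Comparison: convergence is better here. The chosen plan sets against it an arene-CH2 bond made by plain allylation of 2, a stereocentre formed without any beta-hydride pathway, and fewer steps overall.

**Alternative 3: coumarin ring opening.** The cut is the ring A-carbonyl bond; the carbonyl, both alkene carbons, ring B and its 2-oxygen come from 7-(methoxymethoxy)coumarin A8. Aryllithium 14 would add to the lactone carbonyl of A8 and the ring would open to A7, the protected Z 2-hydroxychalcone.
- Merits: it uses 13 and 14 of the chosen route and replaces steps 8, 9 and 10 by one step.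
- Weak points: the geometry is Z and the target is E. A7 equilibrates with its ring-closed hemiketal, and the acid needed for deprotection would dehydrate that form to a benzopyrylium salt, a stable dead end. Isomerisation would have to come first and would compete with ring closure. The ketone forms in the presence of aryllithium and can be attacked again, and conjugate addition at C4 of A8 competes.
- Comparison: on paper this road is two operations shorter and shares the same key step. The chosen plan sets against it an E alkene delivered by the dehydration itself and no intermediate that can aromatise to a pyrylium ion.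

Key step: step 7

Assumption: the (Sa,S,S) enantiomer of phosphoramidite L* (from (S)-BINOL and bis[(S)-1-(2-methoxyphenyl)ethyl]amine) is taken to give the R centre; if the sense proves opposite, the (Ra,R,R) antipode is used and nothing else changes.

Assumption: 10 is taken as purchasable, and L* is prepared by the standard two-step route from BINOL, PCl3 and the amine, which is not counted.

## Route

Step 1
Reactants: 1 5-methoxyresorcinol
Product: 2 1-methoxy-3,5-bis(methoxymethoxy)benzene
Conditions: MOMCl, i-Pr2NEt, CH2Cl2, 0 °C to rt
Reagents that add atoms: chloromethyl methyl ether, COCCl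
Why: Acetal-forming O-alkylation of both phenols (Williamson type); MOM is the ortho-directing group for both later lithiations and leaves under mild acid.

Step 2
Reactants: 2 1-methoxy-3,5-bis(methoxymethoxy)benzene; 3 prenyl bromide (1-bromo-3-methylbut-2-ene)
Product: 6 5-methoxy-1,3-bis(methoxymethoxy)-2-(3-methylbut-2-enyl)benzene, via aryllithium 4 (not isolated), via arylcopper 5 (not isolated)
Conditions: n-BuLi, THF, 0 °C; CuBr·SMe2, -40 °C; 3, -40 °C to rt
Reagents that add atoms: none
Why: Directed ortho-metalation at the C-H flanked and chelated by two OMOM groups, exchange to the monovalent arylcopper, then SN2 allylation at the primary carbon of 3; copper suppresses SN2' attack and bromine-lithium exchange, and the C2-symmetric product is readily told from the OMOM/OMe-flanked regioisomer.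

Step 3
Reactants: 6 5-methoxy-1,3-bis(methoxymethoxy)-2-(3-methylbut-2-enyl)benzene
Product: 7 (E)-4-[4-methoxy-2,6-bis(methoxymethoxy)phenyl]-2-methylbut-2-en-1-ol
Conditions: SeO2 (0.5 equiv), t-BuOOH, salicylic acid (cat.), CH2Cl2, 0 °C to rt
Reagents that add atoms: selenium dioxide, O=[Se]=O (delivers the oxygen); tert-butyl hydroperoxide, CC(C)(C)OO (terminal oxidant that reoxidises selenium)
Why: Riley-type allylic oxidation (ene reaction with SeO2, then [2,3]-sigmatropic shift), which on a trisubstituted alkene functionalises only the E methyl group of the more substituted end; any enal from over-oxidation has the same geometry and can be returned to 7 with NaBH4.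

Step 4
Reactants: 7 (E)-4-[4-methoxy-2,6-bis(methoxymethoxy)phenyl]-2-methylbut-2-en-1-ol
Product: 9 2-[(E)-4-chloro-3-methylbut-2-enyl]-5-methoxy-1,3-bis(methoxymethoxy)benzene, via allylic mesylate 8 (not isolated)
Conditions: MsCl, 2,4,6-collidine, LiCl, DMF, 0 °C
Reagents that add atoms: lithium chloride, [Li+].[Cl-]
Why: Mesylation and in situ SN2 displacement by chloride at the primary allylic carbon; under these buffered conditions no allylic transposition or E/Z scrambling is expected and the MOM acetals are untouched.

Step 5
Reactants: 10 4-bromo-2-methylbutan-2-ol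
Product: 11 [(4-bromo-2-methylbutan-2-yl)oxy]triethylsilane
Conditions: Et3SiOTf, 2,6-lutidine, CH2Cl2, -78 to 0 °C
Reagents that add atoms: triethylsilyl trifluoromethanesulfonate, CC[Si](CC)(CC)OS(=O)(=O)C(F)(F)F
Why: Silylation of a tertiary alcohol with the silyl triflate and a hindered base; the triethylsilyl ether is inert to magnesium, copper and butyllithium and leaves in the final acid step.

Step 6
Reactants: 11 [(4-bromo-2-methylbutan-2-yl)oxy]triethylsilane
Product: 12 [3-methyl-3-(triethylsilyloxy)butyl]magnesium bromide (about 1 M in Et2O, titrated and used directly)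
Conditions: Mg turnings, I2 (cat.), Et2O, reflux
Reagents that add atoms: magnesium, [Mg]
Why: Grignard formation by insertion of magnesium into a primary C-Br bond; the oxygen is gamma to the metal, so beta-elimination is impossible, and Et2O is used because the key step loses selectivity in THF.

Step 7
Reactants: 9 2-[(E)-4-chloro-3-methylbut-2-enyl]-5-methoxy-1,3-bis(methoxymethoxy)benzene; 12 [3-methyl-3-(triethylsilyloxy)butyl]magnesium bromide
Product: 13 triethyl{[(5R)-5-{[4-methoxy-2,6-bis(methoxymethoxy)phenyl]methyl}-2,6-dimethylhept-6-en-2-yl]oxy}silane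
Conditions: CuBr·SMe2 (5 mol %), (Sa,S,S)-L* (6 mol %), CH2Cl2, -78 °C; 12 in Et2O added over 3 h
Reagents that add atoms: none
Why: Copper-catalysed asymmetric allylic alkylation of a 2-methyl-substituted (beta-disubstituted) allylic chloride with a primary alkyl Grignard reagent, a known reaction type for this substrate class. Transmetalation of 12 to the ligated monovalent copper bromide gives a chiral alkylcopper species that binds the alkene of 9 and adds oxidatively at the gamma carbon (the CH next to the benzylic CH2) anti to the departing chloride, giving a sigma-allyl trivalent copper intermediate. Reductive elimination from this intermediate is faster than its sigma-pi-sigma shift to the alpha terminus, so the C2-C3 bond forms at the inner carbon and the double bond moves out to become the isopropenyl group, whose methyl is the 2-methyl of 9. No ring is closed. The new stereocentre is controlled by the phosphoramidite alone, which decides the face of the planar gamma carbon reached by the copper-bound alkyl group; the stated ligand enantiomer is the one expected to give R. Two selectivities are needed, gamma over alpha and one face over the other. The first is secured by the chloride leaving group, the non-coordinating solvent, the low temperature, the slow addition of 12 (which keeps the less selective dialkylcuprate from building up) and the unbranched CH2Ar substituent on the gamma carbon; the second rests on the single E geometry of 9 fixed in step 3, since the Z isomer would give the other enantiomer. The arene is fully protected, has no acidic or electrophilic site and stays a spectator.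

Step 8
Reactants: 13 triethyl{[(5R)-5-{[4-methoxy-2,6-bis(methoxymethoxy)phenyl]methyl}-2,6-dimethylhept-6-en-2-yl]oxy}silane
Product: 16 1-{6-methoxy-2,4-bis(methoxymethoxy)-3-[(2R)-5-methyl-2-(prop-1-en-2-yl)-5-(triethylsilyloxy)hexyl]phenyl}ethan-1-one, via aryllithium 14 (not isolated), via tetrahedral adduct 15 (not isolated)
Conditions: n-BuLi, THF, -10 to 0 °C; MeC(O)N(OMe)Me, -78 to 0 °C; aq. NH4Cl
Reagents that add atoms: N-methoxy-N-methylacetamide, CC(=O)N(C)OC
Why: Directed ortho-metalation between OMOM and OMe (the two open positions are equivalent) and Weinreb ketone synthesis, in which the chelated adduct 15 survives until work-up so that no second addition occurs; no diamine additive is used, so the much slower metalation of the allylic C-H at the stereocentre should not compete.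

Step 9
Reactants: 17 2,4-dihydroxybenzaldehyde
Product: 18 2,4-bis(methoxymethoxy)benzaldehyde
Conditions: NaH, MOMCl, DMF, 0 °C to rt
Reagents that add atoms: chloromethyl methyl ether, COCCl
Why: O-alkylation of both phenoxides; NaH is needed because the 2-OH is hydrogen-bonded to the aldehyde, and protection keeps the aldehyde electrophilic under the basic condensation.

Step 10
Reactants: 16 1-{6-methoxy-2,4-bis(methoxymethoxy)-3-[(2R)-5-methyl-2-(prop-1-en-2-yl)-5-(triethylsilyloxy)hexyl]phenyl}ethan-1-one; 18 2,4-bis(methoxymethoxy)benzaldehyde
Product: 20 (E)-3-[2,4-bis(methoxymethoxy)phenyl]-1-{6-methoxy-2,4-bis(methoxymethoxy)-3-[(2R)-5-methyl-2-(prop-1-en-2-yl)-5-(triethylsilyloxy)hexyl]phenyl}prop-2-en-1-one, via aldol adduct 19 (not isolated)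
Conditions: KOH, EtOH/H2O, rt
Reagents that add atoms: none
Why: Claisen-Schmidt condensation: the only enolate available (the methyl ketone) adds to the non-enolisable aldehyde and E1cB dehydration of 19 gives the conjugated E enone; with every phenol protected no flavanone can form, and the stereocentre has no acidic hydrogen under hydroxide.

Step 11
Reactants: 20 (E)-3-[2,4-bis(methoxymethoxy)phenyl]-1-{6-methoxy-2,4-bis(methoxymethoxy)-3-[(2R)-5-methyl-2-(prop-1-en-2-yl)-5-(triethylsilyloxy)hexyl]phenyl}prop-2-en-1-one
Product: 21 (E)-1-{2,4-dihydroxy-3-[(2R)-5-hydroxy-5-methyl-2-(prop-1-en-2-yl)hexyl]-6-methoxyphenyl}-3-(2,4-dihydroxyphenyl)prop-2-en-1-one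
Conditions: aq. HCl (to about 1 M), MeOH, rt
Reagents that add atoms: none
Why: Acid-catalysed acetal exchange removes the four MOM groups and solvolysis removes the silyl ether in one operation; dilute acid at room temperature is chosen to stay below the threshold for protonation of the 1,1-disubstituted alkene, ionisation of the tertiary alcohol and flavanone closure, and the stereocentre is not involved.

## Compound list

1 | 5-methoxyresorcinol | COc1cc(O)cc(O)c1 | starting material
2 | 1-methoxy-3,5-bis(methoxymethoxy)benzene | COCOc1cc(OC)cc(OCOC)c1 | intermediate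
3 | prenyl bromide (1-bromo-3-methylbut-2-ene) | CC(C)=CCBr | starting material
4 | [4-methoxy-2,6-bis(methoxymethoxy)phenyl]lithium | [Li]c1c(OCOC)cc(OC)cc1OCOC | intermediate (not isolated)
5 | [4-methoxy-2,6-bis(methoxymethoxy)phenyl]copper | [Cu]c1c(OCOC)cc(OC)cc1OCOC | intermediate (not isolated)
6 | 5-methoxy-1,3-bis(methoxymethoxy)-2-(3-methylbut-2-enyl)benzene | CC(C)=CCc1c(OCOC)cc(OC)cc1OCOC | intermediate
7 | (E)-4-[4-methoxy-2,6-bis(methoxymethoxy)phenyl]-2-methylbut-2-en-1-ol | OC/C(C)=C/Cc1c(OCOC)cc(OC)cc1OCOC | intermediate
8 | (E)-4-[4-methoxy-2,6-bis(methoxymethoxy)phenyl]-2-methylbut-2-enyl methanesulfonate | CS(=O)(=O)OC/C(C)=C/Cc1c(OCOC)cc(OC)cc1OCOC | intermediate (not isolated)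
9 | 2-[(E)-4-chloro-3-methylbut-2-enyl]-5-methoxy-1,3-bis(methoxymethoxy)benzene | ClC/C(C)=C/Cc1c(OCOC)cc(OC)cc1OCOC | intermediate
10 | 4-bromo-2-methylbutan-2-ol | CC(C)(O)CCBr | starting material
11 | [(4-bromo-2-methylbutan-2-yl)oxy]triethylsilane | CC[Si](CC)(CC)OC(C)(C)CCBr | intermediate
12 | [3-methyl-3-(triethylsilyloxy)butyl]magnesium bromide | CC[Si](CC)(CC)OC(C)(C)CC[Mg]Br | intermediate
13 | triethyl{[(5R)-5-{[4-methoxy-2,6-bis(methoxymethoxy)phenyl]methyl}-2,6-dimethylhept-6-en-2-yl]oxy}silane | C=C(C)[C@H](CCC(C)(C)O[Si](CC)(CC)CC)Cc1c(OCOC)cc(OC)cc1OCOC | intermediate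
14 | {6-methoxy-2,4-bis(methoxymethoxy)-3-[(2R)-5-methyl-2-(prop-1-en-2-yl)-5-(triethylsilyloxy)hexyl]phenyl}lithium | C=C(C)[C@H](CCC(C)(C)O[Si](CC)(CC)CC)Cc1c(OCOC)cc(OC)c([Li])c1OCOC | intermediate (not isolated)
15 | lithium 1-{6-methoxy-2,4-bis(methoxymethoxy)-3-[(2R)-5-methyl-2-(prop-1-en-2-yl)-5-(triethylsilyloxy)hexyl]phenyl}-1-[methoxy(methyl)amino]ethan-1-olate (either configuration at the new carbon) | C=C(C)[C@H](CCC(C)(C)O[Si](CC)(CC)CC)Cc1c(OCOC)cc(OC)c(C(C)(O[Li])N(C)OC)c1OCOC | intermediate (not isolated)
16 | 1-{6-methoxy-2,4-bis(methoxymethoxy)-3-[(2R)-5-methyl-2-(prop-1-en-2-yl)-5-(triethylsilyloxy)hexyl]phenyl}ethan-1-one | C=C(C)[C@H](CCC(C)(C)O[Si](CC)(CC)CC)Cc1c(OCOC)cc(OC)c(C(C)=O)c1OCOC | intermediate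
17 | 2,4-dihydroxybenzaldehyde | O=Cc1ccc(O)cc1O | starting material
18 | 2,4-bis(methoxymethoxy)benzaldehyde | O=Cc1ccc(OCOC)cc1OCOC | intermediate
19 | 3-[2,4-bis(methoxymethoxy)phenyl]-3-hydroxy-1-{6-methoxy-2,4-bis(methoxymethoxy)-3-[(2R)-5-methyl-2-(prop-1-en-2-yl)-5-(triethylsilyloxy)hexyl]phenyl}propan-1-one (both carbinol epimers) | C=C(C)[C@H](CCC(C)(C)O[Si](CC)(CC)CC)Cc1c(OCOC)cc(OC)c(C(=O)CC(O)c2ccc(OCOC)cc2OCOC)c1OCOC | intermediate (not isolated)
20 | (E)-3-[2,4-bis(methoxymethoxy)phenyl]-1-{6-methoxy-2,4-bis(methoxymethoxy)-3-[(2R)-5-methyl-2-(prop-1-en-2-yl)-5-(triethylsilyloxy)hexyl]phenyl}prop-2-en-1-one | C=C(C)[C@H](CCC(C)(C)O[Si](CC)(CC)CC)Cc1c(OCOC)cc(OC)c(C(=O)/C=C/c2ccc(OCOC)cc2OCOC)c1OCOC | intermediate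
21 | (E)-1-{2,4-dihydroxy-3-[(2R)-5-hydroxy-5-methyl-2-(prop-1-en-2-yl)hexyl]-6-methoxyphenyl}-3-(2,4-dihydroxyphenyl)prop-2-en-1-one | C=C(C)[C@H](CCC(C)(C)O)Cc1c(O)cc(OC)c(C(=O)/C=C/c2ccc(O)cc2O)c1O | target

## Step count and risks

Total: 11 steps. Longest linear sequence: 8 steps from 1 (steps 1, 2, 3, 4, 7, 8, 10, 11). Side branches: steps 5 and 6 (Grignard reagent) and step 9 (aldehyde).

**Step 7 (key step).** Regiocontrol may erode through alpha attack, either by allyl equilibration on copper or by an uncatalysed background substitution. Facial discrimination may be insufficient, because the gamma substituent is a CH2 group bound to a bulky 2,6-bis(OMOM)aryl ring that can chelate magnesium or copper. Any E/Z erosion in 9 would pass directly into the enantiomeric purity.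

Fallback, from 7 back to 13, replacing steps 4 and 7:
- Sharpless asymmetric epoxidation of 7 (Ti(OiPr)4, L-(+)-diethyl tartrate, t-BuOOH, 4 Å sieves, CH2Cl2, -20 °C) should give [(2S,3S)-3-{[4-methoxy-2,6-bis(methoxymethoxy)phenyl]methyl}-2-methyloxiran-2-yl]methanol F1, by the usual face rule for E 2-methyl-3-substituted allylic alcohols.
- Excess 12 with catalytic CuI (THF/Et2O, -30 °C) should open F1 at the less substituted C3 with inversion to give (2R,3R)-3-{[4-methoxy-2,6-bis(methoxymethoxy)phenyl]methyl}-2,6-dimethyl-6-(triethylsilyloxy)heptane-1,2-diol F2.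
- Thiocarbonyldiimidazole (toluene, 80 °C) converts F2 into (4R)-4-methyl-4-[(2R)-1-[4-methoxy-2,6-bis(methoxymethoxy)phenyl]-5-methyl-5-(triethylsilyloxy)hexan-2-yl]-1,3-dioxolane-2-thione F3.
- Corey-Winter olefination of F3 (P(OMe)3, 110 °C) returns 13. The stereocentre then comes from the tartrate and never sits next to a carbonyl.

**Step 3.** Over-oxidation to the enal, stalling at partial conversion, or oxidative attack on the electron-rich ring would lower the supply of 7.

Fallback, from 6 back to 7: cross-metathesis of 6 with excess methacrolein (second-generation Hoveyda-Grubbs catalyst, CH2Cl2, 40 °C, loss of 2-methylpropene) should give the thermodynamically favoured (E)-4-[4-methoxy-2,6-bis(methoxymethoxy)phenyl]-2-methylbut-2-enal F4. Luche reduction (NaBH4, CeCl3·7H2O, MeOH, 0 °C) then gives 7.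

**Step 8.** Proton transfer from the acetyl methyl of the amide to the hindered aryllithium would return 13, and incomplete metalation would do the same.

Fallback, from 13 back to 16:
- 14, generated as in step 8, is quenched with the non-enolisable DMF to give 6-methoxy-2,4-bis(methoxymethoxy)-3-[(2R)-5-methyl-2-(prop-1-en-2-yl)-5-(triethylsilyloxy)hexyl]benzaldehyde F5.
- MeMgBr (THF, 0 °C) gives 1-{6-methoxy-2,4-bis(methoxymethoxy)-3-[(2R)-5-methyl-2-(prop-1-en-2-yl)-5-(triethylsilyloxy)hexyl]phenyl}ethan-1-ol F6 as a mixture of carbinol epimers, which is of no consequence.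
- Dess-Martin periodinane (NaHCO3, CH2Cl2) oxidises F6 to 16.

**Step 10.** The di-ortho-substituted ketone is twisted out of conjugation, so enolate addition may be slow, the reaction may stall at the aldol stage, and long exposure to hydroxide may partly remove the silyl ether.

Fallback, from 13 and 18 back to 20, bypassing 16:
- Horner-Wadsworth-Emmons reaction of 18 with diethyl {2-[methoxy(methyl)amino]-2-oxoethyl}phosphonate (NaH, THF) gives (E)-3-[2,4-bis(methoxymethoxy)phenyl]-N-methoxy-N-methylprop-2-enamide F7.
- Addition of 14 (from 13) to F7 at -78 °C, a 1,2-addition to the amide carbonyl, gives 20 after work-up.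

**Step 11.** Acid may trigger ring closures before all acetals are gone: flavanone formation by the 2'-OH, chroman formation by phenol attack on the protonated isopropenyl group, or ether formation or elimination at the tertiary alcohol.

Fallback, from 20 to 21 in two orthogonal operations without a solvolytic medium:
- Tetrabutylammonium fluoride (THF, 0 °C) removes the silyl group to give (E)-3-[2,4-bis(methoxymethoxy)phenyl]-1-{3-[(2R)-5-hydroxy-5-methyl-2-(prop-1-en-2-yl)hexyl]-6-methoxy-2,4-bis(methoxymethoxy)phenyl}prop-2-en-1-one F8.
- The phenolic MOM ethers of F8 are then cleaved on the heterogeneous acid NaHSO4·SiO2 in CH2Cl2 at rt to give 21.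

## Further compounds

F1 | step 7 | [(2S,3S)-3-{[4-methoxy-2,6-bis(methoxymethoxy)phenyl]methyl}-2-methyloxiran-2-yl]methanol | OC[C@]1(C)O[C@H]1Cc2c(OCOC)cc(OC)cc2OCOC
F2 | step 7 | (2R,3R)-3-{[4-methoxy-2,6-bis(methoxymethoxy)phenyl]methyl}-2,6-dimethyl-6-(triethylsilyloxy)heptane-1,2-diol | OC[C@](C)(O)[C@H](CCC(C)(C)O[Si](CC)(CC)CC)Cc1c(OCOC)cc(OC)cc1OCOC
F3 | step 7 | (4R)-4-methyl-4-[(2R)-1-[4-methoxy-2,6-bis(methoxymethoxy)phenyl]-5-methyl-5-(triethylsilyloxy)hexan-2-yl]-1,3-dioxolane-2-thione | S=C1OC[C@](C)(O1)[C@H](CCC(C)(C)O[Si](CC)(CC)CC)Cc2c(OCOC)cc(OC)cc2OCOC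
F4 | step 3 | (E)-4-[4-methoxy-2,6-bis(methoxymethoxy)phenyl]-2-methylbut-2-enal | O=C/C(C)=C/Cc1c(OCOC)cc(OC)cc1OCOC
F5 | step 8 | 6-methoxy-2,4-bis(methoxymethoxy)-3-[(2R)-5-methyl-2-(prop-1-en-2-yl)-5-(triethylsilyloxy)hexyl]benzaldehyde | C=C(C)[C@H](CCC(C)(C)O[Si](CC)(CC)CC)Cc1c(OCOC)cc(OC)c(C=O)c1OCOC
F6 | step 8 | 1-{6-methoxy-2,4-bis(methoxymethoxy)-3-[(2R)-5-methyl-2-(prop-1-en-2-yl)-5-(triethylsilyloxy)hexyl]phenyl}ethan-1-ol (both carbinol epimers) | C=C(C)[C@H](CCC(C)(C)O[Si](CC)(CC)CC)Cc1c(OCOC)cc(OC)c(C(C)O)c1OCOC
F7 | step 10 | (E)-3-[2,4-bis(methoxymethoxy)phenyl]-N-methoxy-N-methylprop-2-enamide | CON(C)C(=O)/C=C/c1ccc(OCOC)cc1OCOC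
F8 | step 11 | (E)-3-[2,4-bis(methoxymethoxy)phenyl]-1-{3-[(2R)-5-hydroxy-5-methyl-2-(prop-1-en-2-yl)hexyl]-6-methoxy-2,4-bis(methoxymethoxy)phenyl}prop-2-en-1-one | C=C(C)[C@H](CCC(C)(C)O)Cc1c(OCOC)cc(OC)c(C(=O)/C=C/c2ccc(OCOC)cc2OCOC)c1OCOC
A1 | alternative 1 | (E)-3-[2,4-bis(methoxymethoxy)phenyl]-1-{2,4-dihydroxy-3-[(2R)-5-hydroxy-5-methyl-2-(prop-1-en-2-yl)hexyl]-6-methoxyphenyl}prop-2-en-1-one | C=C(C)[C@H](CCC(C)(C)O)Cc1c(O)cc(OC)c(C(=O)/C=C/c2ccc(OCOC)cc2OCOC)c1O
A2 | alternative 1 | 2,4-dihydroxy-3-[(2R)-5-hydroxy-5-methyl-2-(prop-1-en-2-yl)hexyl]-6-methoxybenzaldehyde | C=C(C)[C@H](CCC(C)(C)O)Cc1c(O)cc(OC)c(C=O)c1O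
A3 | alternative 1 | 1-ethynyl-2,4-bis(methoxymethoxy)benzene | C#Cc1ccc(OCOC)cc1OCOC
A4 | alternative 2 | (E)-3-[2,4-bis(methoxymethoxy)phenyl]-1-{6-methoxy-2,4-bis(methoxymethoxy)-3-[(2R)-5-methyl-2-(prop-1-en-2-yl)-5-(triethylsilyloxy)hexyl]phenyl}prop-2-en-1-one (identical with 20) | C=C(C)[C@H](CCC(C)(C)O[Si](CC)(CC)CC)Cc1c(OCOC)cc(OC)c(C(=O)/C=C/c2ccc(OCOC)cc2OCOC)c1OCOC
A5 | alternative 2 | [(2S)-5-methyl-2-(prop-1-en-2-yl)-5-(triethylsilyloxy)hexyl]zinc iodide (S by the priority of zinc; same spatial arrangement as in 21) | C=C(C)[C@H](CCC(C)(C)O[Si](CC)(CC)CC)C[Zn]I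
A6 | alternative 2 | (E)-3-[2,4-bis(methoxymethoxy)phenyl]-1-[3-bromo-6-methoxy-2,4-bis(methoxymethoxy)phenyl]prop-2-en-1-one | COCOc1cc(OC)c(C(=O)/C=C/c2ccc(OCOC)cc2OCOC)c(OCOC)c1Br
A7 | alternative 3 | (Z)-3-[2-hydroxy-4-(methoxymethoxy)phenyl]-1-{6-methoxy-2,4-bis(methoxymethoxy)-3-[(2R)-5-methyl-2-(prop-1-en-2-yl)-5-(triethylsilyloxy)hexyl]phenyl}prop-2-en-1-one | C=C(C)[C@H](CCC(C)(C)O[Si](CC)(CC)CC)Cc1c(OCOC)cc(OC)c(C(=O)/C=C\c2ccc(OCOC)cc2O)c1OCOC
A8 | alternative 3 | 7-(methoxymethoxy)-2H-chromen-2-one | O=c1ccc2ccc(OCOC)cc2o1
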